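The numbers are assumed; no experiment stands behind them.

The constants set up a race for the starting material: it leaves by an uncatalysed first-order step and by a catalysed step that is pseudo-first-order at any given catalyst concentration, but the catalyst has to grow out of the precatalyst.

    starting material + catalyst → catalyst + target (k1 = 18 /M/s, Ea1 = 42.0 kJ/mol)
    starting material → side product (k2 = 0.088 /s, Ea2 = 85.0 kJ/mol)
    precatalyst → catalyst (k3 = 0.037 /s, Ea3 = 78.0 kJ/mol)
    (constants at 20 °C)

| flask | starting material | precatalyst | temperature | time |
|---|---|---|---|---|
| winter | 0.33 M | 2 mol% | 20 °C | 80 s |
| noon | 0.33 M | 2 mol% | 28 °C | 80 s |
| summer | 0.33 M | 2 mol% | 36 °C | 80 s |

* which of the two there is more of at the end, winter (target / side product)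
* which of the two there is more of at the end, noon (target / side product)
* which of the two there is more of at the end, summer (target / side product)
* target at the end, in percent of the starting material charged, winter
* target at the end, in percent of the starting material charged, noon
* target at the end, in percent of the starting material charged, summer

- constants are those at 20 °C; use the activation energies for any other temperature

The bench rule counts lifetimes and then takes the selectivity factor. In the winter flask the starting material lives 11.4 s against the side step, so 80 s is 7.02 lifetimes, and hardly any of it gets through the run past that step. If the whole charge of precatalyst counted as catalyst, at 0.006600 M, the catalysed constant would be 0.119 /s, larger than the side-step constant of 0.088 /s. That selectivity factor of 1.35 promises 57.5% target.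

The rule needs the catalyst present while the starting material is. In the winter flask, however, the precatalyst lives 27.0 s, longer than the starting material lives against the side step, and the ratio of the precatalyst constant to the side-step constant, 0.420, stands below one. Averaged over the survival of the starting material against the side step, the share of catalyst present is reckoned as the precatalyst constant over the sum of those two constants, 29.6% in winter. Multiplying the catalysed constant by that share and dividing by the side-step constant gives 0.400, and this is the race number: target made per side product made, so that the target's share is the race number over one plus the race number. The weighting counts the side step as the drain on the starting material, though the catalysed path adds 0.0352 /s to the 0.088 /s; a drain faster than the side step gives the precatalyst less time, so this reckoning should stand high.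

Warming lifts the constants according to their activation energies, 42.0 kJ/mol, 85.0 kJ/mol and 78.0 kJ/mol:

| Flask | Catalysed constant | Side step | Precatalyst step | Race number | Reckoned target |
|---|---|---|---|---|---|
| winter | 0.119 /s | 0.088 /s | 0.037 /s | 0.400 | 28.6% |
| noon | 0.188 /s | 0.222 /s | 0.0866 /s | 0.237 | 19.2% |
| summer | 0.290 /s | 0.535 /s | 0.194 /s | 0.144 | 12.6% |

The forecast names side product as the larger product in each flask and gives 23%, 16.3% and 11.7% target, on these grounds: “Warming favours the high-barrier side reaction over the low-barrier catalysed step”.

The flasks end with 23.1%, 16.3% and 11.2% target, against 76.9%, 83.7% and 88.8% side product. In the winter flask at 40.0 s, the starting material is down to 0.305% of its charge while 22.8% of the catalyst charged is still precatalyst. A summer neighbour charged with 3.4 mol% precatalyst has its race number raised to 0.245, which reckons 19.7%, and it ends at 16.6% target.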